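## Structural features

The target 7 is a diaryl ether of two brominated benzyl alcohols and has no stereocentre. Ring A carries CH2OH at C1, Br at C2, the ether oxygen at C3, OH at C4, Br at C5 and H at C6; ring B carries CH2OH at C1, the ether oxygen at C2, OH at C3 and C4, Br at C5 and H at C6. The single ether oxygen joins C3 of ring A to C2 of ring B and has four ortho neighbours (Br and OH on ring A, CH2OH and OH on ring B), so the C–O–C unit is crowded. Both rings are bromocatechol units oxidised at C3 and C4: in ring A the oxygen O3 is the bridge, and in ring B the catechol is free and the bridge sits on the neighbouring C2, which gives ring B three contiguous C–O carbons. Fragile groups are the free catechol (air oxidation above neutral pH), the two benzyl alcohols para to a phenol OH (quinone methide formation, solvolysis) and three aryl bromides, which exclude low-valent metals, lithiation and hydrogenolysis. The real difficulty is the tetra-ortho-substituted C–O bond between two electron-rich rings, together with the exact placing of three bromines, above all the one at C2 of ring A between CH2OH and the ether oxygen. The key step exploits the position of C2 of ring B, ortho to the C3/C4 catechol and ortho to the one-carbon group on C1. With C3/C4 oxidised to an ortho-quinone and C1 bearing a formyl group, C2 is the electrophilic end of both the enal C1=C2 and the dienone O=C4–C5=C6–C1=C2, while C5, the only other such end, already carries the bromine the target needs.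

## Logic of the disconnections

In one sentence: the phenol oxygen of 2 is added to C2 of 3, which is made in the flask by dehydrogenation of 1.

7 ⇒ 6. The two benzylic C–H bonds of each CH2OH are cut, so both alcohols are taken back to formyl groups. The alcohols para to a phenol OH are the most fragile groups of 7 and are best made last. As formyl groups they deactivate both rings against over-bromination and over-oxidation, and on ring B the formyl group is what makes C2 electrophilic in the key step. The forward step must reduce two aldehydes without touching three C–Br bonds or ionising the product alcohols.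

6 ⇒ 5. The C5–Br bond of ring A is cut. This carbon is ortho to the only free phenol of ring A, whose other ortho and para positions are occupied, so the bromine can be introduced last by electrophilic substitution. The gain is that ring A can come from purchasable 2. The forward step must brominate once, on ring A, and leave C6 of ring B alone.

5 ⇒ 4. The O–CH3 bond on O4 of ring A is cut. The methyl group tells the two oxygens of ring A apart, so only O3 can act as nucleophile, and it keeps ring A from becoming a quinone in the oxidative step. The forward step must cleave one aryl methyl ether in the presence of a diaryl ether, two aldehydes and a catechol.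

4 ⇒ 2 + 3 (3 ⇐ 1). The bond between the ether oxygen and C2 of ring B is cut, with the oxygen staying on ring A. Ring B is taken back to 3, in which C2 is a C–H carbon made electrophilic by oxidation, so that two nucleophilic phenols are joined by polarity reversal of one of them. The gain is large: both partners are purchasable benzaldehydes, ring B needs no leaving group, and its third oxygen arrives by C–H functionalisation with the catechol left free. The forward step must attack C2 and not C6 or C5, must go through oxygen, and must oxidise 1 only.

## Other disconnections considered

Alternative 1: The same C–O bond is cut in the classical sense, phenoxide plus aryl halide, and this is the first plan that comes to mind. The forward key step would be nucleophilic aromatic substitution of the phenoxide of 2 on 2-fluoro-3,4-dimethoxybenzaldehyde A1, activated by its ortho formyl group, to give diaryl ether A2; a copper- or palladium-catalysed coupling is the variant. The fluorine-bearing carbon of A1 is deactivated by two methoxy donors, one of them para to the formyl group, and the nucleophile is a weakly basic phenoxide flanked by Br and OMe, so forcing conditions are to be expected. The metal-catalysed variants would have to tell the C–Br bond of 2 from the intended halide. The plan also needs three O-methyl groups removed and the ring B bromine added afterwards, and it makes no use of the innate reactivity of the catechol.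

Alternative 2: The same bond is cut with the roles reversed, ring A as electrophile through a phenoxonium ion. Two-electron oxidation of 3,5-dibromo-4-hydroxybenzaldehyde A3 (Tl(NO3)3 in methanol, or at an anode) in the presence of the ring B phenol 5-bromo-2-hydroxy-3,4-dimethoxybenzaldehyde A4 would give the ortho-quinol ether A5 by attack at a bromine-bearing ortho carbon. Zinc reduction would then expel bromide to give diaryl ether A6. Three grounds speak against it. A4 is the more electron-rich phenol and would be oxidised first, so the cross-coupling would compete with self-coupling. A6 lacks the bromine at C2 of ring A, and later bromination would be directed para to the ether oxygen, to C6. A tribrominated analogue of A3 carrying that bromine from the start would be attacked at the less hindered ortho carbon, so the wrong bromine would be lost.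

Alternative 3: Ring B is built from open-chain and four-membered precursors by a Danheiser benzannulation, the ether oxygen being carried in on an alkyne. Heating the 1,2-dioxygenated alkyne A7, made from ring A, with cyclobutenone A8 would pass through a vinylketene, a (2+2) adduct, a second ring opening and a 6π closure to a pentasubstituted phenol. The ketene carbonyl carbon bonds to the more nucleophilic alkyne carbon, which in A7 is the one bearing the aryloxy group (it is β to the better methoxy donor). The expected product is therefore A9, with the aryloxy group on the central carbon of the three C–O carbons and not next to the one-carbon substituent as 7 requires. Dioxyacetylenes such as A7 are also barely isolable, and the plan is several steps longer than the chosen one.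

Key step: step 1

Remark on the chemistry: 1 and 2 are taken to be purchasable, and rotation about the two aryl–O bonds of 7 is taken to be fast, so no axial stereochemistry is addressed.

## Route

Step 1
Reactants: 1 3-bromo-4,5-dihydroxybenzaldehyde; 2 2-bromo-3-hydroxy-4-methoxybenzaldehyde
Product: 4 5-bromo-2-(2-bromo-3-formyl-6-methoxyphenoxy)-3,4-dihydroxybenzaldehyde, via ortho-quinone 3 (not isolated)
Conditions: Ag2O, Na2SO4, MeCN, 0 °C, filter; then 2, Cs2CO3 (0.2 equiv), MeCN, −20 → 0 °C
Reagents that add atoms: none
Why: Ag2O should dehydrogenate catechol 1 to the electron-poor ortho-quinone 3 under neutral, water-free conditions that leave the formyl group alone (the classical silver oxide route to ortho-quinones), and the filtered solution is used at once. The phenoxide of 2, kept at low concentration by the carbonate, should then add through oxygen to C2 of 3 (oxa-Michael addition): C2 is the β-carbon of the enal C1=C2 and also the far end of the dienone O=C4–C5=C6–C1=C2, so the charge of the adduct is shared by the formyl oxygen and O4. Enolisation of the C2–H adduct re-aromatises ring B to the catechol 4, which makes the C–O bond formation irreversible. The closest known reaction type is the conjugate addition of thiols, alkoxides and phenols to ortho-quinones that carry a conjugated acceptor, the same mode by which catechol-derived diaryl ethers are believed to arise in nature. No ring is closed and no stereocentre is formed. The step needs O- over C-arylation, which the substrate secures because the ring of 2 is deactivated by CHO and Br and its only open para position is ortho to the formyl group. It needs attack at C2 and not at C6 or C5 of 3, secured because attack at C6 gives an enolate stabilised by one carbonyl only and C5, the second 1,6-terminus, already carries the bromine of the target. It needs oxidation of one partner only, secured because 2 is a mono-phenol whose O4 is capped as the methyl ether and which never meets the oxidant.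

Step 2
Reactants: 4 5-bromo-2-(2-bromo-3-formyl-6-methoxyphenoxy)-3,4-dihydroxybenzaldehyde
Product: 5 5-bromo-2-(2-bromo-3-formyl-6-hydroxyphenoxy)-3,4-dihydroxybenzaldehyde
Conditions: BBr3 (6 equiv), CH2Cl2, −78 °C → rt; then H2O
Reagents that add atoms: none
Why: Lewis acid cleavage of an aryl methyl ether (BBr3 demethylation); the diaryl ether, the aryl bromides and the formyl groups are inert to BBr3 at these temperatures, and the catechol is only held as a borate until the aqueous work-up.

Step 3
Reactants: 5 5-bromo-2-(2-bromo-3-formyl-6-hydroxyphenoxy)-3,4-dihydroxybenzaldehyde
Product: 6 5-bromo-2-(2,5-dibromo-3-formyl-6-hydroxyphenoxy)-3,4-dihydroxybenzaldehyde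
Conditions: Br2 (1.0 equiv), AcOH, 15 °C
Reagents that add atoms: bromine, BrBr
Why: Electrophilic aromatic bromination directed ortho by the free 4-OH of ring A, whose other ortho and para positions are occupied (the pattern of vanillin going to 5-bromovanillin); the only other OH-activated open site, C6 of ring B, lies between Br and CHO and should react much more slowly with one equivalent.

Step 4
Reactants: 6 5-bromo-2-(2,5-dibromo-3-formyl-6-hydroxyphenoxy)-3,4-dihydroxybenzaldehyde
Product: 7 6-bromo-3-[2,5-dibromo-6-hydroxy-3-(hydroxymethyl)phenoxy]-4-(hydroxymethyl)benzene-1,2-diol
Conditions: NaBH4 (excess), THF/MeOH, 0 °C; then aq NH4Cl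
Reagents that add atoms: none
Why: Borohydride reduction of both aryl aldehydes to benzyl alcohols, well precedented for hydroxy- and bromobenzaldehydes; aryl bromides, phenols and the diaryl ether are inert, and a cold buffered quench avoids acid- or base-induced ionisation of the p-hydroxybenzyl alcohols.

## Compound list

1 | 3-bromo-4,5-dihydroxybenzaldehyde | O=Cc1cc(O)c(O)c(Br)c1 | starting material
2 | 2-bromo-3-hydroxy-4-methoxybenzaldehyde | COc1ccc(C=O)c(Br)c1O | starting material
3 | 5-bromo-3,4-dioxocyclohexa-1,5-diene-1-carbaldehyde | O=CC1=CC(=O)C(=O)C(Br)=C1 | intermediate
4 | 5-bromo-2-(2-bromo-3-formyl-6-methoxyphenoxy)-3,4-dihydroxybenzaldehyde | COc1ccc(C=O)c(Br)c1Oc1c(C=O)cc(Br)c(O)c1O | intermediate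
5 | 5-bromo-2-(2-bromo-3-formyl-6-hydroxyphenoxy)-3,4-dihydroxybenzaldehyde | O=Cc1ccc(O)c(Oc2c(C=O)cc(Br)c(O)c2O)c1Br | intermediate
6 | 5-bromo-2-(2,5-dibromo-3-formyl-6-hydroxyphenoxy)-3,4-dihydroxybenzaldehyde | O=Cc1cc(Br)c(O)c(Oc2c(C=O)cc(Br)c(O)c2O)c1Br | intermediate
7 | 6-bromo-3-[2,5-dibromo-6-hydroxy-3-(hydroxymethyl)phenoxy]-4-(hydroxymethyl)benzene-1,2-diol | OCc1cc(Br)c(O)c(Oc2c(CO)cc(Br)c(O)c2O)c1Br | target

## Step count and least certain steps

Total step count: 4. Longest linear sequence: 4 steps (1 and 2 → 4 → 5 → 6 → 7).

Step 1 (key step). Three processes are most likely to go wrong.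
- Loss of site control on 3: the hindered phenoxide may add at the less congested C6, or add and eliminate at C5.
- Redox exchange between product 4 and unreacted 3, followed by a second addition. A wash with aqueous Na2S2O4 at work-up would return any over-oxidised ether to the catechol state.
- Decay of 3 by self-condensation or hydration before the weakly nucleophilic phenoxide captures it.

The fallback changes the approach to the classical substitution and sets out from 2. Nucleophilic aromatic substitution of 2 on the fluoroarene A1 (K2CO3, DMSO, 110 °C) should give the diaryl ether 2-(2-bromo-3-formyl-6-methoxyphenoxy)-3,4-dimethoxybenzaldehyde F1 (the same structure as A2). BBr3 in CH2Cl2 should cleave all three methyl ethers to 2-(2-bromo-3-formyl-6-hydroxyphenoxy)-3,4-dihydroxybenzaldehyde F2. Br2 (2 equiv) in AcOH should then brominate ortho to the 4-OH of each ring, at C5 of ring A and at C5 of ring B (the latter also para to the ether oxygen). The fallback comes back to the route at 6.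

Step 3. The likely failures are loss of site selectivity (a second bromination at C6 of ring B, para to its 3-OH) and oxidation of the ring B catechol by bromine. The fallback places the second ring A bromine before the coupling and sets out from 1. Br2 in AcOH should brominate 1 at C6, between the formyl group and the 5-OH. This is the ortho mode shown by 3-hydroxy-4-alkoxybenzaldehydes, and the other open carbon is shielded by Br. The product would be 2,5-dibromo-3,4-dihydroxybenzaldehyde F3. MOMCl with NaHCO3 in DMF should alkylate the more acidic OH para to the formyl group and give 2,5-dibromo-3-hydroxy-4-(methoxymethoxy)benzaldehyde F4. Addition of F4 to 3 under the conditions of step 1 should give 5-bromo-2-[2,5-dibromo-3-formyl-6-(methoxymethoxy)phenoxy]-3,4-dihydroxybenzaldehyde F5. HCl in MeOH should remove the acetal, and the fallback comes back to the route at 6.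

Step 4. The likely failure is ionisation of the p-hydroxybenzyl alkoxides to quinone methides under the basic hydride conditions, followed by capture of hydride (over-reduction to a methyl group) or of methanol (methyl ether); the poly-phenoxide may also be reduced sluggishly. The fallback reduces a substrate without free phenols and sets out from 6. Ac2O in pyridine should give 3,4-diacetoxy-2-(6-acetoxy-2,5-dibromo-3-formylphenoxy)-5-bromobenzaldehyde F6. BH3·SMe2 in THF at 0 °C should reduce both aldehydes with no phenoxide present and give 3-[6-acetoxy-2,5-dibromo-3-(hydroxymethyl)phenoxy]-6-bromo-4-(hydroxymethyl)-1,2-phenylene diacetate F7. N2H4·H2O in THF/MeOH at 0 °C should remove the three acetates under nearly neutral conditions, and the fallback comes back to the route at 7.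

## Further compounds

F1 | step 1 | 2-(2-bromo-3-formyl-6-methoxyphenoxy)-3,4-dimethoxybenzaldehyde | COc1ccc(C=O)c(Br)c1Oc1c(C=O)ccc(OC)c1OC
F2 | step 1 | 2-(2-bromo-3-formyl-6-hydroxyphenoxy)-3,4-dihydroxybenzaldehyde | O=Cc1ccc(O)c(Oc2c(C=O)ccc(O)c2O)c1Br
F3 | step 3 | 2,5-dibromo-3,4-dihydroxybenzaldehyde | O=Cc1cc(Br)c(O)c(O)c1Br
F4 | step 3 | 2,5-dibromo-3-hydroxy-4-(methoxymethoxy)benzaldehyde | COCOc1c(Br)cc(C=O)c(Br)c1O
F5 | step 3 | 5-bromo-2-[2,5-dibromo-3-formyl-6-(methoxymethoxy)phenoxy]-3,4-dihydroxybenzaldehyde | COCOc1c(Br)cc(C=O)c(Br)c1Oc1c(C=O)cc(Br)c(O)c1O
F6 | step 4 | 3,4-diacetoxy-2-(6-acetoxy-2,5-dibromo-3-formylphenoxy)-5-bromobenzaldehyde | CC(=O)Oc1c(Br)cc(C=O)c(Br)c1Oc1c(C=O)cc(Br)c(OC(C)=O)c1OC(C)=O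
F7 | step 4 | 3-[6-acetoxy-2,5-dibromo-3-(hydroxymethyl)phenoxy]-6-bromo-4-(hydroxymethyl)-1,2-phenylene diacetate | CC(=O)Oc1c(Br)cc(CO)c(Br)c1Oc1c(CO)cc(Br)c(OC(C)=O)c1OC(C)=O
A1 | alternative 1 | 2-fluoro-3,4-dimethoxybenzaldehyde | COc1ccc(C=O)c(F)c1OC
A2 | alternative 1 | 2-(2-bromo-3-formyl-6-methoxyphenoxy)-3,4-dimethoxybenzaldehyde | COc1ccc(C=O)c(Br)c1Oc1c(C=O)ccc(OC)c1OC
A3 | alternative 2 | 3,5-dibromo-4-hydroxybenzaldehyde | O=Cc1cc(Br)c(O)c(Br)c1
A4 | alternative 2 | 5-bromo-2-hydroxy-3,4-dimethoxybenzaldehyde | COc1c(Br)cc(C=O)c(O)c1OC
A5 | alternative 2 | racemic 5-bromo-2-[(1,3-dibromo-5-formyl-2-oxocyclohexa-3,5-dien-1-yl)oxy]-3,4-dimethoxybenzaldehyde | O=CC1=CC(Br)(Oc2c(C=O)cc(Br)c(OC)c2OC)C(=O)C(Br)=C1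
A6 | alternative 2 | 5-bromo-2-(3-bromo-5-formyl-2-hydroxyphenoxy)-3,4-dimethoxybenzaldehyde | O=Cc1cc(Br)c(O)c(Oc2c(C=O)cc(Br)c(OC)c2OC)c1
A7 | alternative 3 | 2-bromo-4-methoxy-3-[(methoxyethynyl)oxy]benzaldehyde | COC#COc1c(OC)ccc(C=O)c1Br
A8 | alternative 3 | 2-({[tert-butyl(dimethyl)silyl]oxy}methyl)cyclobut-2-en-1-one | CC(C)(C)[Si](C)(C)OCC1=CCC1=O
A9 | alternative 3 | 2-bromo-3-[3-({[tert-butyl(dimethyl)silyl]oxy}methyl)-6-hydroxy-2-methoxyphenoxy]-4-methoxybenzaldehyde | COc1c(CO[Si](C)(C)C(C)(C)C)ccc(O)c1Oc1c(OC)ccc(C=O)c1Br
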